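**Retrosynthetic overview**
- The two prenyl groups are made last, by olefin cross-metathesis of a 6,8-diallyl isoflavone with 2-methyl-2-butene, so that no alkene is present during the thallium oxidation.
- The two allyl groups come from a double aromatic Claisen rearrangement of the 5,7-bis(allyl ether) of the isoflavone core.
- Ring C (the pyranone, the only ring formed) is closed by acid from a beta-keto acetal, which arises by oxidative 1,2-aryl shift of a 2'-hydroxychalcone.
- The chalcone is assembled by a Claisen–Schmidt aldol condensation of a ring A acetophenone (from 2,4,6-trihydroxyacetophenone) with a ring B benzaldehyde (from 2,4-dihydroxybenzaldehyde); this is the fragment union.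
- Protecting groups: benzyl on ring A and MOM on ring B, which keeps the 4'-oxygen distinguishable from the 5- and 7-oxygens.

Assumption: the target SMILES has no stereocentre and no stereogenic double bond, so the compound is achiral and "single enantiomer" needs no asymmetric step.

**Route**

Step 1
Reactants: 1 2,4,6-trihydroxyacetophenone; 2 benzyl bromide
Product: 3 1-[2,4-bis(benzyloxy)-6-hydroxyphenyl]ethanone
Conditions: BnBr (2.1 equiv), K2CO3 (2.2 equiv), DMF, rt, 24 h
Reagents that add atoms: benzyl bromide, BrCc1ccccc1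
Why: Williamson etherification alkylates the para-OH and one ortho-OH, while the last ortho-OH stays hydrogen-bonded to the acetyl carbonyl and is too weakly nucleophilic to react under these mild conditions.

Step 2
Reactants: 4 2,4-dihydroxybenzaldehyde; 5 chloromethyl methyl ether (MOMCl)
Product: 6 2-hydroxy-4-(methoxymethoxy)benzaldehyde
Conditions: MOMCl (1.1 equiv), K2CO3, acetone, 0 °C to rt
Reagents that add atoms: chloromethyl methyl ether, COCCl
Why: Williamson-type O-alkylation is selective for the 4-OH because the 2-OH is chelated to the aldehyde carbonyl.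

Step 3
Reactants: 6 2-hydroxy-4-(methoxymethoxy)benzaldehyde; 7 iodomethane
Product: 8 2-methoxy-4-(methoxymethoxy)benzaldehyde
Conditions: MeI (1.5 equiv), K2CO3, DMF, rt
Reagents that add atoms: iodomethane, CI
Why: Williamson O-methylation of the remaining phenol goes to completion with excess MeI in DMF, and the MOM ether and the aldehyde are inert to K2CO3.

Step 4
Reactants: 3 1-[2,4-bis(benzyloxy)-6-hydroxyphenyl]ethanone; 8 2-methoxy-4-(methoxymethoxy)benzaldehyde
Product: 10 (E)-1-[2,4-bis(benzyloxy)-6-hydroxyphenyl]-3-[2-methoxy-4-(methoxymethoxy)phenyl]prop-2-en-1-one, via beta-hydroxy ketone aldol adduct 9 (not isolated)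
Conditions: KOH (50% aq, excess), EtOH–THF, rt, 36 h; AcOH to pH 6
Reagents that add atoms: none
Why: In this Claisen–Schmidt (crossed aldol) condensation the methyl ketone enolate adds to the non-enolisable aldehyde and E1cB loss of water gives only the conjugated (E)-enone, with benzyl and MOM ethers stable to KOH.

Step 5
Reactants: 10 (E)-chalcone
Product: 11 1-[2,4-bis(benzyloxy)-6-hydroxyphenyl]-3,3-dimethoxy-2-[2-methoxy-4-(methoxymethoxy)phenyl]propan-1-one (racemic)
Conditions: Tl(NO3)3·3H2O (1.2 equiv), MeOH–CH2Cl2, rt, 4–12 h; filter off TlNO3 (thallium salts are highly toxic)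
Reagents that add atoms: methanol, CO
Why: Oxidative 1,2-aryl rearrangement of the chalcone by trivalent thallium (oxythallation of the enone, then migration of the electron-rich 2,4-dioxygenated ring from C-beta to C-alpha with methanol capture) gives the acetal, and its one new stereocentre is racemic and is destroyed in the next step.

Step 6
Reactants: 11 beta-keto dimethyl acetal
Product: 13 5,7-bis(benzyloxy)-3-(4-hydroxy-2-methoxyphenyl)chromen-4-one, via 2-methoxyisoflavanone 12 (not isolated)
Conditions: 10% aq HCl, MeOH–THF, reflux, 3 h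
Reagents that add atoms: none
Why: Acid-catalysed transacetalisation by the free ortho-phenol closes ring C, loss of methanol gives the chromen-4-one, and the same acid cleaves the MOM acetal while the benzyl ethers survive.

Step 7
Reactants: 13 5,7-bis(benzyloxy)-3-(4-hydroxy-2-methoxyphenyl)chromen-4-one; 5 chloromethyl methyl ether
Product: 14 5,7-bis(benzyloxy)-3-[2-methoxy-4-(methoxymethoxy)phenyl]chromen-4-one
Conditions: MOMCl (1.5 equiv), K2CO3, acetone, rt to 40 °C
Reagents that add atoms: chloromethyl methyl ether, COCCl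
Why: Williamson O-alkylation of the only free phenol puts a base- and heat-stable MOM ether on ring B, so the 4'-oxygen stays distinguishable from the ring A oxygens.

Step 8
Reactants: 14 5,7-bis(benzyloxy)-3-[2-methoxy-4-(methoxymethoxy)phenyl]chromen-4-one
Product: 15 5,7-dihydroxy-3-[2-methoxy-4-(methoxymethoxy)phenyl]chromen-4-one
Conditions: H2 (1 atm), 10% Pd/C, THF–EtOAc, rt, stop after 2 equiv H2
Reagents that add atoms: none
Why: Catalytic hydrogenolysis cleaves the two benzylic C–O bonds at room temperature without reducing the chromone C2=C3 bond or touching the MOM ether in a neutral aprotic solvent.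

Step 9
Reactants: 15 5,7-dihydroxy-3-[2-methoxy-4-(methoxymethoxy)phenyl]chromen-4-one; 16 allyl bromide
Product: 17 5,7-bis(allyloxy)-3-[2-methoxy-4-(methoxymethoxy)phenyl]chromen-4-one
Conditions: allyl bromide (4 equiv), K2CO3 (4 equiv), DMF, 60 °C, 16 h
Reagents that add atoms: allyl bromide, C=CCBr
Why: In this Williamson O-allylation the 7-OH reacts fast and the chelated 5-OH is forced with excess allyl bromide in warm DMF, the MOM ether being inert.

Step 10
Reactants: 17 5,7-bis(allyloxy)-3-[2-methoxy-4-(methoxymethoxy)phenyl]chromen-4-one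
Product: 19 6,8-diallyl-5,7-dihydroxy-3-[2-methoxy-4-(methoxymethoxy)phenyl]chromen-4-one, via 8-allyl-7-hydroxy mono-Claisen phenol 18 (not isolated)
Conditions: N,N-diethylaniline, 200–210 °C, Ar, sealed tube, 6 h
Reagents that add atoms: none
Why: In this double aromatic Claisen rearrangement ([3,3]-sigmatropic shift, then tautomerisation) C6 and C8 are the only free ring A positions and a migration that lands on an occupied carbon moves on by a Cope shift, so every pathway converges on the 6,8-diallyl-5,7-diol.

Step 11
Reactants: 19 6,8-diallyl-5,7-dihydroxy-3-[2-methoxy-4-(methoxymethoxy)phenyl]chromen-4-one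
Product: 20 6,8-diallyl-5,7-dihydroxy-3-(4-hydroxy-2-methoxyphenyl)chromen-4-one
Conditions: 3 M aq HCl, MeOH, 50 °C, 3 h
Reagents that add atoms: none
Why: Acid-catalysed methanolysis cleaves the MOM acetal, and monosubstituted allyl groups do not cyclise onto the neighbouring phenols under these conditions, which is why the acid step comes before the prenyl groups exist.

Step 12
Reactants: 20 6,8-diallyl-5,7-dihydroxy-3-(4-hydroxy-2-methoxyphenyl)chromen-4-one; 21 2-methyl-2-butene
Product: 22 5,7-dihydroxy-3-(4-hydroxy-2-methoxyphenyl)-6,8-bis(3-methylbut-2-enyl)chromen-4-one (target)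
Conditions: 2-methyl-2-butene (large excess), second-generation Grubbs catalyst RuCl2(=CHPh)(PCy3)(H2IMes) (10 mol %), CH2Cl2, 40 °C, sealed tube, 16 h
Reagents that add atoms: 2-methyl-2-butene, CC=C(C)C
Why: In this olefin cross-metathesis each terminal allyl alkene exchanges its CH2 end for the isopropylidene unit of 2-methyl-2-butene with loss of propene, the ruthenium carbene tolerates free phenols and the chromone, and the new trisubstituted alkene has no E/Z isomers.

**Compound list**
1 | 2,4,6-trihydroxyacetophenone | CC(=O)c1c(O)cc(O)cc1O | starting material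
2 | benzyl bromide | BrCc1ccccc1 | starting material
3 | 1-[2,4-bis(benzyloxy)-6-hydroxyphenyl]ethanone | CC(=O)c1c(O)cc(OCc2ccccc2)cc1OCc1ccccc1 | intermediate
4 | 2,4-dihydroxybenzaldehyde | O=Cc1ccc(O)cc1O | starting material
5 | chloromethyl methyl ether | COCCl | starting material
6 | 2-hydroxy-4-(methoxymethoxy)benzaldehyde | COCOc1ccc(C=O)c(O)c1 | intermediate
7 | iodomethane | CI | starting material
8 | 2-methoxy-4-(methoxymethoxy)benzaldehyde | COCOc1ccc(C=O)c(OC)c1 | intermediate
9 | 1-[2,4-bis(benzyloxy)-6-hydroxyphenyl]-3-hydroxy-3-[2-methoxy-4-(methoxymethoxy)phenyl]propan-1-one (racemic aldol adduct, not isolated) | COCOc1ccc(C(O)CC(=O)c2c(O)cc(OCc3ccccc3)cc2OCc2ccccc2)c(OC)c1 | intermediate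
10 | (E)-1-[2,4-bis(benzyloxy)-6-hydroxyphenyl]-3-[2-methoxy-4-(methoxymethoxy)phenyl]prop-2-en-1-one | COCOc1ccc(/C=C/C(=O)c2c(O)cc(OCc3ccccc3)cc2OCc2ccccc2)c(OC)c1 | intermediate
11 | 1-[2,4-bis(benzyloxy)-6-hydroxyphenyl]-3,3-dimethoxy-2-[2-methoxy-4-(methoxymethoxy)phenyl]propan-1-one (racemic) | COCOc1ccc(C(C(OC)OC)C(=O)c2c(O)cc(OCc3ccccc3)cc2OCc2ccccc2)c(OC)c1 | intermediate
12 | 5,7-bis(benzyloxy)-2-methoxy-3-[2-methoxy-4-(methoxymethoxy)phenyl]chroman-4-one (racemic diastereomer mixture, not isolated) | COCOc1ccc(C2C(OC)Oc3cc(OCc4ccccc4)cc(OCc4ccccc4)c3C2=O)c(OC)c1 | intermediate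
13 | 5,7-bis(benzyloxy)-3-(4-hydroxy-2-methoxyphenyl)chromen-4-one | COc1cc(O)ccc1-c1coc2cc(OCc3ccccc3)cc(OCc3ccccc3)c2c1=O | intermediate
14 | 5,7-bis(benzyloxy)-3-[2-methoxy-4-(methoxymethoxy)phenyl]chromen-4-one | COCOc1ccc(-c2coc3cc(OCc4ccccc4)cc(OCc4ccccc4)c3c2=O)c(OC)c1 | intermediate
15 | 5,7-dihydroxy-3-[2-methoxy-4-(methoxymethoxy)phenyl]chromen-4-one | COCOc1ccc(-c2coc3cc(O)cc(O)c3c2=O)c(OC)c1 | intermediate
16 | allyl bromide | C=CCBr | starting material
17 | 5,7-bis(allyloxy)-3-[2-methoxy-4-(methoxymethoxy)phenyl]chromen-4-one | COCOc1ccc(-c2coc3cc(OCC=C)cc(OCC=C)c3c2=O)c(OC)c1 | intermediate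
18 | 8-allyl-5-(allyloxy)-7-hydroxy-3-[2-methoxy-4-(methoxymethoxy)phenyl]chromen-4-one (not isolated) | COCOc1ccc(-c2coc3c(CC=C)c(O)cc(OCC=C)c3c2=O)c(OC)c1 | intermediate
19 | 6,8-diallyl-5,7-dihydroxy-3-[2-methoxy-4-(methoxymethoxy)phenyl]chromen-4-one | COCOc1ccc(-c2coc3c(CC=C)c(O)c(CC=C)c(O)c3c2=O)c(OC)c1 | intermediate
20 | 6,8-diallyl-5,7-dihydroxy-3-(4-hydroxy-2-methoxyphenyl)chromen-4-one | COc1cc(O)ccc1-c1coc2c(CC=C)c(O)c(CC=C)c(O)c2c1=O | intermediate
21 | 2-methyl-2-butene | CC=C(C)C | starting material
22 | 5,7-dihydroxy-3-(4-hydroxy-2-methoxyphenyl)-6,8-bis(3-methylbut-2-enyl)chromen-4-one | COc1cc(O)ccc1-c1coc2c(CC=C(C)C)c(O)c(CC=C(C)C)c(O)c2c1=O | target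

**Summary**
Total step count: 12.
Longest linear sequence: 11 steps (2,4-dihydroxybenzaldehyde 4 to target 22 through steps 2–12); the ring A branch is 1 step before the convergence.

**Steps most likely to fail, with fallbacks**

Step 5 (thallium oxidative rearrangement). The nitric acid set free can strip the ring B MOM ether early and expose a phenol to the oxidant, and 2'-hydroxychalcones can divert to aurones. The fallback sets out from chalcone 10. NaOAc in refluxing EtOH closes it by intramolecular oxa-Michael addition to the racemic flavanone 5,7-bis(benzyloxy)-2-[2-methoxy-4-(methoxymethoxy)phenyl]chroman-4-one F1. PhI(OAc)2 with catalytic H2SO4 in CH(OMe)3 at rt then effects a metal-free oxidative 2,3-aryl shift of the flavanone to the isoflavone (14, or 13 where MOM has already been lost). The crude product is put through the HCl/MeOH conditions of step 6 so that everything converges, and the fallback comes back to the route at 13.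

Step 10 (double Claisen rearrangement). At 200 °C the second migration may stall, and the ortho-allylphenol formed first can close to a dihydrobenzofuran. The fallback sets out from diol 15. NIS (2.1 equiv) in DMF at 0 °C iodinates the only two free positions of the strongly activated ring A to give 5,7-dihydroxy-6,8-diiodo-3-[2-methoxy-4-(methoxymethoxy)phenyl]chromen-4-one F2. A double Stille coupling with allyltributylstannane (Pd(PPh3)4, a zerovalent palladium complex, DMF, 90 °C) then puts both allyl groups directly on carbon. This replaces steps 9 and 10 and comes back to the route at 19.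

Step 12 (double cross-metathesis on a free triphenol). The ortho-allylphenol units can chelate ruthenium, isomerise to propenyl groups or stop after one exchange. The fallback sets out from triol 20. Ac2O, pyridine and DMAP mask all three phenols as 4-(5,7-diacetoxy-6,8-diallyl-4-oxochromen-3-yl)-3-methoxyphenyl acetate F3. The same cross-metathesis with 2-methyl-2-butene and the second-generation Grubbs catalyst gives 4-[5,7-diacetoxy-6,8-bis(3-methylbut-2-enyl)-4-oxochromen-3-yl]-3-methoxyphenyl acetate F4. K2CO3 in MeOH at rt removes the acetates by transesterification without acid, and the fallback comes back to the route at 22.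

**Further compounds**
F1 | step 5 | 5,7-bis(benzyloxy)-2-[2-methoxy-4-(methoxymethoxy)phenyl]chroman-4-one (racemic) | COCOc1ccc(C2CC(=O)c3c(OCc4ccccc4)cc(OCc4ccccc4)cc3O2)c(OC)c1
F2 | step 10 | 5,7-dihydroxy-6,8-diiodo-3-[2-methoxy-4-(methoxymethoxy)phenyl]chromen-4-one | COCOc1ccc(-c2coc3c(I)c(O)c(I)c(O)c3c2=O)c(OC)c1
F3 | step 12 | 4-(5,7-diacetoxy-6,8-diallyl-4-oxochromen-3-yl)-3-methoxyphenyl acetate | COc1cc(OC(C)=O)ccc1-c1coc2c(CC=C)c(OC(C)=O)c(CC=C)c(OC(C)=O)c2c1=O
F4 | step 12 | 4-[5,7-diacetoxy-6,8-bis(3-methylbut-2-enyl)-4-oxochromen-3-yl]-3-methoxyphenyl acetate | COc1cc(OC(C)=O)ccc1-c1coc2c(CC=C(C)C)c(OC(C)=O)c(CC=C(C)C)c(OC(C)=O)c2c1=O
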